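Q stands at the end of this chain, so whatever a flask has made of Q has already left D, and the question is how much D each flask still holds at the asked time.

| flask | J | E | L | X | temperature | remark | time |
|---|---|---|---|---|---|---|---|
| Thursday's | 10 mM | 1.2 equiv | 1.2 equiv | 1.1 equiv | 75 °C | run made earlier |  |
| Sunday's | 15 mM | 1.2 equiv | 1.2 equiv | 1.1 equiv | 108 °C | run made earlier |  |
| midnight | 20 mM | 1.20 equiv | 1.20 equiv | 1.10 equiv | 120 °C |  | 25 h |
| summer | 20 mM | 1.20 equiv | 1.20 equiv | 1.10 equiv | 60 °C |  | 25 h |
| spring | 20 mM | 1.20 equiv | 1.20 equiv | 1.10 equiv | 90 °C |  | 25 h |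

| run | time / h | D / % | Q / % | J / % |
|---|---|---|---|---|
| Thursday's | 15.0 | 59.5 | 0.7 | 40.6 |
| Thursday's | 30.0 | 75.3 | 1.1 | 23.3 |
| Thursday's | 60.0 | 84.3 | 4.1 | 10.2 |
| Thursday's | 96.0 | 85.1 | 7.9 | 5.0 |
| Thursday's | 192 | 79.8 | 17.7 | 0.8 |
| Sunday's | 2.50 | 71.0 | 2.6 | 23.9 |
| Sunday's | 5.00 | 76.3 | 10.3 | 10.7 |
| Sunday's | 10.0 | 70.8 | 22.4 | 3.6 |
| Sunday's | 20.0 | 55.7 | 42.0 | 0.5 |
| Sunday's | 40.0 | 35.7 | 62.1 | 0 |

(each reading ± 0.3 percentage points)

- steps under discussion: J + E -> D; L + D -> Z; X + Z -> Q

1. the flask with the highest amount of D, in percent of the J charged ("all alike" if they lie within 1.5 percentage points) (midnight / summer / spring / all alike)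
2. final D, as a percentage of the J charged, in midnight
3. final D, as a percentage of the J charged, in summer
4. final D, as a percentage of the J charged, in spring

I build the flask one step at a time, beginning with J + E -> D alone. From J at 30.0 h in Thursday's run, through the second-order law with the E excess, I read J's lifetime under E at the new charge as 5.72 h at 75 °C. Sunday's J at 5.00 h reads 0.717 h at 108 °C. A straight line of the logarithm against temperature gives 2.22 h in spring. Dividing 25 h by that gives 11.2: the lifetime count, time in the flask over a step's lifetime at the charge. The same law turns this count into J left, 2.94% in spring, so with this step alone D stands at 97.1%. Summer's count of 1.70 gives D 66.3%, and midnight's 74.2 gives >99.9%.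

Now I add L + D -> Z. Sunday's fall of D from 20.0 h to 40.0 h reads D's lifetime under L as 19.0 h, and Thursday's growth of Q from 96.0 h to 192 h reads 355 h. The same line gives spring a count of 0.267, summer 0.0187 and midnight 3.81. L keeps a constant excess of 0.200 over J and D together, so I use the excess law again, with L in the place of E and D's count in the place of J's, and multiply the share it leaves into the D of the first step, as if that D stood from the start: 76.3% in spring, 65.1% in summer, 15.8% in midnight.

The last step, X + Z -> Q, stands behind D. The gap in Sunday's balance at 20.0 h is 1.80%, far less than the Q beside it, so I take L + D -> Z as the rate-limiting step and change nothing. I commit to spring.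

The forecast also says spring, with D 78% (74% to 81%) there, 62% in summer and 18% in midnight: “about 97% of J is converted and about 20% of D is lost”. Its spring and midnight lie above mine, its summer below mine.

The flasks give spring as the highest: D 77.8% in spring, 63.4% in summer, 17.4% in midnight.

    J + E → D (k = 0.329 L mol⁻¹ min⁻¹, Ea = 68.0 kJ mol⁻¹)
    L + D → Z (k = 0.00806 L mol⁻¹ min⁻¹, Ea = 100 kJ mol⁻¹)
    X + Z → Q (k = 0.319 L mol⁻¹ min⁻¹, Ea = 78.0 kJ mol⁻¹)
    (constants at 90 °C)

Spring's count of 11.2 put J at 2.94%, and that flask holds 2.62%. The neighbour is the summer flask run at 85 °C. Moving down the same lines from spring gives a count of 8.20 for J and 0.171 for D, hence J 5.39% and D 80.6%. That neighbour holds J 4.91% and D 82.5%.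

The readings were generated by integration from invented constants; scatter was added.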